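**Plan**

1. Retrosynthesis: the two aryl–CHO bonds and the two carbinol methyls are cut first. The bicycle is then cut at C3a–C8a and C7–C8 (alkyne plus vinylcyclopropane), the tether at C3–C3a (sp3–sp2 coupling), and the quaternary carbon at C1–C8a and C1–CH3 (lactone enolate chemistry).
2. Enabling feature: the alkene C8=C8a sits on the ring-fusion carbon bonded to quaternary C1, and C3a–C4(Me)–C5–C6–C7 is a five-carbon arc ending at the carbinol-bearing CH. This maps onto a terminal alkyne on C1 joined through C2–C3 to a vinylcyclopropane (alkene C3a=C4, ring C5–C6–C7, ester on C7).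
3. Forward: coumarin → chiral dihydrocoumarin → quaternary centre → open-chain vinyl compound; Suzuki union with a cyclopropyl vinyl iodide; alkyne; one step then closes the five- and seven-membered rings together; hydrogenation, methyl addition, double formylation and MOM removal follow.
4. Stereochemistry: benzylic centre from asymmetric CuH reduction; C1 from alkylation anti to the benzylic isobutyl group of the lactone; cyclopropane from Charette cyclopropanation; C3a and C7 from the stereospecific cycloaddition (Z alkene, trans ester); C4 from ester-directed hydrogenation.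

Key step: step 20

Remark: the cycloaddition adds suprafacially across the five-carbon unit with retention at the ester carbon, so an E alkene would place H-3a trans to the C7 ester; the tether is therefore set cis to the cyclopropane (Z alkene).
Remark: bicyclic compounds are numbered as in the target (C1 quaternary, C3a ring-fusion CH, C4 methyl-bearing, C7 ester- or carbinol-bearing, alkene C8=C8a).
Remark: the ligand antipode written in step 3 is assumed to give the (4S) lactone; if the sense of induction is opposite, the other antipode is used.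

**Route**

Step 1
Reactants: 1 benzene-1,3,5-triol (phloroglucinol); 2 ethyl 5-methyl-3-oxohexanoate
Product: 3 5,7-dihydroxy-4-(2-methylpropyl)-2H-chromen-2-one
Conditions: CF3SO3H (neat), 0 °C → rt
Reagents that add atoms: none
Why: Pechmann condensation (Friedel–Crafts attack of the symmetrical triol on the ketone, dehydration and lactonisation), which can give only one regioisomer.

Step 2
Reactants: 3 5,7-dihydroxy-4-(2-methylpropyl)-2H-chromen-2-one
Product: 4 5,7-bis(methoxymethoxy)-4-(2-methylpropyl)-2H-chromen-2-one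
Conditions: MOMCl, i-Pr2NEt, CH2Cl2, 0 °C → rt
Reagents that add atoms: chloromethyl methyl ether, COCCl
Why: O-alkylation of both phenols (MOM ether formation) gives groups that survive bases and organometallics and later direct the ortho-lithiation.

Step 3
Reactants: 4 5,7-bis(methoxymethoxy)-4-(2-methylpropyl)-2H-chromen-2-one
Product: 5 (4S)-5,7-bis(methoxymethoxy)-4-(2-methylpropyl)-3,4-dihydro-2H-chromen-2-one
Conditions: Cu(OAc)2·H2O (5 mol%), (R)-DTBM-SEGPHOS (5 mol%), (EtO)2MeSiH, t-BuOH, toluene, 0 °C → rt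
Reagents that add atoms: none
Why: Asymmetric copper hydride conjugate reduction of the β,β-disubstituted unsaturated lactone, in which ligand-bound CuH adds hydride to one face of C4 and sets the benzylic centre (4S) while t-BuOH protonates the copper enolate.

Step 4
Reactants: 5 (4S)-5,7-bis(methoxymethoxy)-4-(2-methylpropyl)-3,4-dihydro-2H-chromen-2-one
Product: 7 (3S,4S)-5,7-bis(methoxymethoxy)-3-methyl-4-(2-methylpropyl)-3,4-dihydro-2H-chromen-2-one, via lithium enolate 6 (not isolated)
Conditions: LiN(i-Pr)2, THF, −78 °C; MeI, −78 → −40 °C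
Reagents that add atoms: iodomethane, CI
Why: Lactone enolate alkylation in which methyl enters trans to the benzylic isobutyl group; the C3 configuration is erased again in step 5, so only clean mono-methylation matters.

Step 5
Reactants: 7 (3S,4S)-5,7-bis(methoxymethoxy)-3-methyl-4-(2-methylpropyl)-3,4-dihydro-2H-chromen-2-one
Product: 9 (3R,4R)-3-(hydroxymethyl)-5,7-bis(methoxymethoxy)-3-methyl-4-(2-methylpropyl)-3,4-dihydro-2H-chromen-2-one, via lithium enolate 8 (not isolated)
Conditions: LiN(i-Pr)2, THF, −78 °C; CH2O (gas from cracked paraformaldehyde), −78 °C; AcOH, −78 °C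
Reagents that add atoms: formaldehyde, C=O
Why: Aldol addition of the lactone enolate to formaldehyde, in which the isobutyl group on lactone C4, held pseudoaxial by the peri OMOM group, blocks one face so that the CH2OH carbon enters trans to it and fixes the quaternary centre, the cold acidic quench keeping the alkoxide from attacking the aryl ester.

Step 6
Reactants: 9 (3R,4R)-3-(hydroxymethyl)-5,7-bis(methoxymethoxy)-3-methyl-4-(2-methylpropyl)-3,4-dihydro-2H-chromen-2-one
Product: 10 (3R,4R)-3-{[tert-butyl(dimethyl)silyl]oxymethyl}-5,7-bis(methoxymethoxy)-3-methyl-4-(2-methylpropyl)-3,4-dihydro-2H-chromen-2-one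
Conditions: TBSCl, imidazole, DMF, rt
Reagents that add atoms: tert-butyl(chloro)dimethylsilane, CC(C)(C)[Si](C)(C)Cl
Why: Silylation of the primary alcohol removes the β-alkoxide that could otherwise trigger retro-aldol loss of formaldehyde in step 8.

Step 7
Reactants: 10 (3R,4R)-3-{[tert-butyl(dimethyl)silyl]oxymethyl}-5,7-bis(methoxymethoxy)-3-methyl-4-(2-methylpropyl)-3,4-dihydro-2H-chromen-2-one
Product: 11 (3R,4R)-3-{[tert-butyl(dimethyl)silyl]oxymethyl}-5,7-bis(methoxymethoxy)-3-methyl-4-(2-methylpropyl)-3,4-dihydro-2H-chromen-2-ol (both C2 epimers)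
Conditions: i-Bu2AlH (1.2 equiv), CH2Cl2, −78 °C; aq. potassium sodium tartrate
Reagents that add atoms: none
Why: Partial reduction of the lactone to the lactol, the aluminium hemiacetal being stable at −78 °C and the α-carbon being quaternary so nothing can epimerise.

Step 8
Reactants: 11 (3R,4R)-3-{[tert-butyl(dimethyl)silyl]oxymethyl}-5,7-bis(methoxymethoxy)-3-methyl-4-(2-methylpropyl)-3,4-dihydro-2H-chromen-2-ol
Product: 12 2-[(3R,4S)-3-{[tert-butyl(dimethyl)silyl]oxymethyl}-3,6-dimethylhept-1-en-4-yl]-3,5-bis(methoxymethoxy)phenol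
Conditions: Ph3PCH3Br, KOt-Bu, THF, 0 → 50 °C
Reagents that add atoms: methyltriphenylphosphonium bromide, C[P+](c1ccccc1)(c1ccccc1)c1ccccc1.[Br-]
Why: Wittig methylenation of the open hydroxy-aldehyde form of the lactol turns the former lactone carbon into a vinyl group and frees the phenol.

Step 9
Reactants: 12 2-[(3R,4S)-3-{[tert-butyl(dimethyl)silyl]oxymethyl}-3,6-dimethylhept-1-en-4-yl]-3,5-bis(methoxymethoxy)phenol
Product: 13 tert-butyl{[(2R,3S)-2-ethenyl-2,5-dimethyl-3-[2,4,6-tris(methoxymethoxy)phenyl]hexyl]oxy}dimethylsilane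
Conditions: MOMCl, i-Pr2NEt, CH2Cl2, 0 °C → rt
Reagents that add atoms: chloromethyl methyl ether, COCCl
Why: MOM ether formation on the liberated phenol gives the symmetrical tris-MOM arene needed for the later double ortho-lithiation.

Step 10
Reactants: 14 prop-2-yn-1-ol
Product: 16 (2Z)-3-iodo-2-methylprop-2-en-1-ol, via cyclic vinylmagnesium alkoxide 15 (not isolated)
Conditions: MeMgBr (2.5 equiv), CuI (10 mol%), THF, −10 °C → rt; I2, −20 °C
Reagents that add atoms: methylmagnesium bromide, C[Mg]Br; iodine, II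
Why: Copper-catalysed anti carbomagnesiation of the propargylic alkoxide places methyl on C2 and magnesium on C3 in a five-membered chelate cis to the CH2O group, and iodinolysis with retention gives the Z iodide.

Step 11
Reactants: 16 (2Z)-3-iodo-2-methylprop-2-en-1-ol
Product: 18 methyl (2E,4Z)-5-iodo-4-methylpenta-2,4-dienoate, via iodoenal 17 (not isolated)
Conditions: MnO2, Ph3P=CHCO2Me, CH2Cl2, rt
Reagents that add atoms: methyl (triphenylphosphoranylidene)acetate, COC(=O)C=P(c1ccccc1)(c1ccccc1)c1ccccc1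
Why: Allylic oxidation and Wittig olefination in one flask, the stabilised ylide giving the E enoate and trapping the Z iodoenal before it can isomerise.

Step 12
Reactants: 18 methyl (2E,4Z)-5-iodo-4-methylpenta-2,4-dienoate
Product: 19 (2E,4Z)-5-iodo-4-methylpenta-2,4-dien-1-ol
Conditions: i-Bu2AlH (2.2 equiv), CH2Cl2, −78 °C; aq. potassium sodium tartrate
Reagents that add atoms: none
Why: 1,2-Reduction of the conjugated ester to the allylic alcohol, which leaves the vinyl iodide untouched.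

Step 13
Reactants: 19 (2E,4Z)-5-iodo-4-methylpenta-2,4-dien-1-ol
Product: 20 [(1R,2R)-2-[(1Z)-1-iodoprop-1-en-2-yl]cyclopropyl]methanol
Conditions: Et2Zn, CH2I2, DME, CH2Cl2, −10 °C; (4S,5S)-2-butyl-N,N,N′,N′-tetramethyl-1,3,2-dioxaborolane-4,5-dicarboxamide, then 19, −10 °C → rt
Reagents that add atoms: diiodomethane, ICI
Why: Charette asymmetric Simmons–Smith cyclopropanation, in which the zinc alkoxide bound to the chiral dioxaborolane delivers CH2 to one face of the allylic E alkene only (the iodoalkene is remote and electron-poor), the (4S,5S) ligand giving the (1R,2R) ring and the E geometry becoming the trans relationship.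

Step 14
Reactants: 20 [(1R,2R)-2-[(1Z)-1-iodoprop-1-en-2-yl]cyclopropyl]methanol
Product: 21 (1R,2R)-2-[(1Z)-1-iodoprop-1-en-2-yl]cyclopropane-1-carboxylic acid
Conditions: TEMPO (10 mol%), PhI(OAc)2, MeCN/H2O, rt
Reagents that add atoms: water, O
Why: Oxoammonium oxidation of the primary alcohol to the aldehyde and on to the acid through its hydrate, conditions that tolerate the vinyl iodide and the cyclopropane.

Step 15
Reactants: 21 (1R,2R)-2-[(1Z)-1-iodoprop-1-en-2-yl]cyclopropane-1-carboxylic acid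
Product: 22 methyl (1R,2R)-2-[(1Z)-1-iodoprop-1-en-2-yl]cyclopropane-1-carboxylate
Conditions: MeI, K2CO3, DMF, rt
Reagents that add atoms: iodomethane, CI
Why: SN2 O-methylation of the carboxylate gives the ester that later activates the adjacent ring bond and becomes the carbinol.

Step 16
Reactants: 13 tert-butyl{[(2R,3S)-2-ethenyl-2,5-dimethyl-3-[2,4,6-tris(methoxymethoxy)phenyl]hexyl]oxy}dimethylsilane; 22 methyl (1R,2R)-2-[(1Z)-1-iodoprop-1-en-2-yl]cyclopropane-1-carboxylate
Product: 24 methyl (1R,2R)-2-[(2Z,6R,7S)-6-{[tert-butyl(dimethyl)silyl]oxymethyl}-6,9-dimethyl-7-[2,4,6-tris(methoxymethoxy)phenyl]dec-2-en-2-yl]cyclopropane-1-carboxylate, via alkylborane 23 (not isolated)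
Conditions: 9-BBN, THF, rt → 50 °C; then 22, Pd(dppf)Cl2 (5 mol%), AsPh3, Cs2CO3, DMF/H2O, rt
Reagents that add atoms: none
Why: Anti-Markovnikov hydroboration of the vinyl group followed by B-alkyl Suzuki–Miyaura coupling on zerovalent palladium joins C3 to C3a with retention of the Z geometry of the iodide.

Step 17
Reactants: 24 methyl (1R,2R)-2-[(2Z,6R,7S)-6-{[tert-butyl(dimethyl)silyl]oxymethyl}-6,9-dimethyl-7-[2,4,6-tris(methoxymethoxy)phenyl]dec-2-en-2-yl]cyclopropane-1-carboxylate
Product: 25 methyl (1R,2R)-2-[(2Z,6R,7S)-6-(hydroxymethyl)-6,9-dimethyl-7-[2,4,6-tris(methoxymethoxy)phenyl]dec-2-en-2-yl]cyclopropane-1-carboxylate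
Conditions: TBAF, AcOH, THF, rt
Reagents that add atoms: none
Why: Fluoride-mediated desilylation, buffered with acetic acid so that the methyl ester is not touched.

Step 18
Reactants: 25 methyl (1R,2R)-2-[(2Z,6R,7S)-6-(hydroxymethyl)-6,9-dimethyl-7-[2,4,6-tris(methoxymethoxy)phenyl]dec-2-en-2-yl]cyclopropane-1-carboxylate
Product: 26 methyl (1R,2R)-2-[(2Z,6R,7R)-6-formyl-6,9-dimethyl-7-[2,4,6-tris(methoxymethoxy)phenyl]dec-2-en-2-yl]cyclopropane-1-carboxylate
Conditions: Dess–Martin periodinane, CH2Cl2, 0 °C → rt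
Reagents that add atoms: none
Why: Dess–Martin oxidation of the neopentyl alcohol gives an aldehyde that has no α-hydrogen and cannot epimerise (the 7R label reflects a priority change only).

Step 19
Reactants: 26 methyl (1R,2R)-2-[(2Z,6R,7R)-6-formyl-6,9-dimethyl-7-[2,4,6-tris(methoxymethoxy)phenyl]dec-2-en-2-yl]cyclopropane-1-carboxylate
Product: 27 methyl (1R,2R)-2-[(2Z,6R,7S)-6-ethynyl-6,9-dimethyl-7-[2,4,6-tris(methoxymethoxy)phenyl]dec-2-en-2-yl]cyclopropane-1-carboxylate
Conditions: dimethyl (1-diazo-2-oxopropyl)phosphonate, K2CO3, MeOH, 0 °C → rt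
Reagents that add atoms: dimethyl (1-diazo-2-oxopropyl)phosphonate, COP(=O)(OC)C(=[N+]=[N-])C(C)=O
Why: Ohira–Bestmann homologation of the non-enolisable aldehyde gives the terminal alkyne on the quaternary carbon, and methanol as solvent cannot scramble a methyl ester.

Step 20
Reactants: 27 methyl (1R,2R)-2-[(2Z,6R,7S)-6-ethynyl-6,9-dimethyl-7-[2,4,6-tris(methoxymethoxy)phenyl]dec-2-en-2-yl]cyclopropane-1-carboxylate
Product: 28 methyl (1R,3aR,7R)-1,4-dimethyl-1-{(1S)-3-methyl-1-[2,4,6-tris(methoxymethoxy)phenyl]butyl}-1,2,3,3a,6,7-hexahydroazulene-7-carboxylate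
Conditions: [Rh(CO)2Cl]2 (5 mol%), toluene, 90 °C
Reagents that add atoms: none
Why: Monovalent rhodium binds the alkyne and the alkene, inserts into the cyclopropane bond between the vinyl-bearing and the ester-bearing carbon to give an allyl–alkyl rhodacycle, the alkyne inserts and reductive elimination releases the product, the closest known reaction type being the intramolecular rhodium-catalysed [5+2] cycloaddition of alkynes with vinylcyclopropanes. The five-membered ring closes through the C1–C2–C3 tether when the internal alkyne carbon bonds to the tether-bearing alkene carbon (C8a–C3a), and the seven-membered ring is the five vinylcyclopropane carbons plus the two alkyne carbons, completed by the C8–C7 bond. Both new bonds form on the same face of the five-carbon unit and with retention at the ester carbon, so C7 (R) is the (1R) cyclopropane carbon, and C3a (R) follows from the (2R) cyclopropane carbon together with the Z alkene, which places H-3a cis to the ester. The quaternary centre is a spectator, so the step is stereospecific and needs no facial selection. What it does need is cleavage of the more substituted ring bond, which the trans ester secures electronically with this catalyst, and enough reactivity from the Z alkene, whose reactive rotamer carries allylic strain between the tether and the ring CH2 and therefore calls for 90–110 °C.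

Step 21
Reactants: 28 methyl (1R,3aR,7R)-1,4-dimethyl-1-{(1S)-3-methyl-1-[2,4,6-tris(methoxymethoxy)phenyl]butyl}-1,2,3,3a,6,7-hexahydroazulene-7-carboxylate
Product: 29 methyl (1R,3aR,4R,7R)-1,4-dimethyl-1-{(1S)-3-methyl-1-[2,4,6-tris(methoxymethoxy)phenyl]butyl}-1,2,3,3a,4,5,6,7-octahydroazulene-7-carboxylate
Conditions: H2 (1 atm), [Ir(cod)(PCy3)(py)]PF6 (3 mol%), CH2Cl2, 0 °C
Reagents that add atoms: none
Why: Ester-directed homogeneous hydrogenation with a cationic iridium catalyst, in which the C7 ester carbonyl on the face of H-3a binds the metal and hydrogen is delivered to that face of C4=C5, putting the C4 methyl trans to H-3a (4R), while the C8=C8a alkene is screened on that face by the benzylic substituent of the adjacent quaternary carbon.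

Step 22
Reactants: 29 methyl (1R,3aR,4R,7R)-1,4-dimethyl-1-{(1S)-3-methyl-1-[2,4,6-tris(methoxymethoxy)phenyl]butyl}-1,2,3,3a,4,5,6,7-octahydroazulene-7-carboxylate
Product: 30 2-[(1R,3aR,4R,7R)-1,4-dimethyl-1-{(1S)-3-methyl-1-[2,4,6-tris(methoxymethoxy)phenyl]butyl}-1,2,3,3a,4,5,6,7-octahydroazulen-7-yl]propan-2-ol
Conditions: MeLi, CeCl3, THF, −78 → −40 °C
Reagents that add atoms: methyllithium, [Li]C
Why: Double addition of the weakly basic methylcerium reagent to the ester (organocerium addition) gives the tertiary alcohol without enolising the doubly activated C7–H, so the C7 configuration is kept.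

Step 23
Reactants: 30 2-[(1R,3aR,4R,7R)-1,4-dimethyl-1-{(1S)-3-methyl-1-[2,4,6-tris(methoxymethoxy)phenyl]butyl}-1,2,3,3a,4,5,6,7-octahydroazulen-7-yl]propan-2-ol
Product: 34 5-[(1S)-1-[(1R,3aR,4R,7R)-7-(2-hydroxypropan-2-yl)-1,4-dimethyl-1,2,3,3a,4,5,6,7-octahydroazulen-1-yl]-3-methylbutyl]-2,4,6-tris(methoxymethoxy)benzene-1,3-dicarbaldehyde, via aryllithium alkoxide 31 (not isolated), via lithium hemiaminal 32 (not isolated), via lithiated hemiaminal 33 (not isolated)
Conditions: n-BuLi (2.1 equiv), TMEDA, THF, −78 → 0 °C; DMF (1.2 equiv), −78 °C; n-BuLi (1.5 equiv), −78 → −20 °C; DMF (3 equiv), −78 °C → rt; AcOH, H2O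
Reagents that add atoms: N,N-dimethylformamide, CN(C)C=O
Why: Directed ortho-metalation followed by DMF formylation, run twice in one flask, each free ring position lying between two OMOM groups and the first formyl group staying masked as its lithium α-amino alkoxide during the second lithiation.

Step 24
Reactants: 34 5-[(1S)-1-[(1R,3aR,4R,7R)-7-(2-hydroxypropan-2-yl)-1,4-dimethyl-1,2,3,3a,4,5,6,7-octahydroazulen-1-yl]-3-methylbutyl]-2,4,6-tris(methoxymethoxy)benzene-1,3-dicarbaldehyde
Product: 35 5-[(1S)-1-[(1R,3aR,4R,7R)-7-(2-hydroxypropan-2-yl)-1,4-dimethyl-1,2,3,3a,4,5,6,7-octahydroazulen-1-yl]-3-methylbutyl]-2,4,6-trihydroxybenzene-1,3-dicarbaldehyde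
Conditions: HCl (1 M), MeOH/THF, 0 °C → rt
Reagents that add atoms: none
Why: Acid-catalysed acetal exchange with methanol removes the three MOM groups, each ortho to a formyl group and therefore cleaved under conditions mild enough for the tertiary alcohol and the ring-fusion alkene.

**Compound list**

1 | benzene-1,3,5-triol | Oc1cc(O)cc(O)c1 | starting material
2 | ethyl 5-methyl-3-oxohexanoate | CCOC(=O)CC(=O)CC(C)C | starting material
3 | 5,7-dihydroxy-4-(2-methylpropyl)-2H-chromen-2-one | CC(C)CC1=CC(=O)Oc2cc(O)cc(O)c12 | intermediate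
4 | 5,7-bis(methoxymethoxy)-4-(2-methylpropyl)-2H-chromen-2-one | CC(C)CC1=CC(=O)Oc2cc(OCOC)cc(OCOC)c12 | intermediate
5 | (4S)-5,7-bis(methoxymethoxy)-4-(2-methylpropyl)-3,4-dihydro-2H-chromen-2-one | CC(C)C[C@H]1CC(=O)Oc2cc(OCOC)cc(OCOC)c12 | intermediate
6 | lithium enolate of 5 | CC(C)C[C@H]1C=C(O[Li])Oc2cc(OCOC)cc(OCOC)c12 | intermediate (not isolated)
7 | (3S,4S)-5,7-bis(methoxymethoxy)-3-methyl-4-(2-methylpropyl)-3,4-dihydro-2H-chromen-2-one | CC(C)C[C@H]1[C@H](C)C(=O)Oc2cc(OCOC)cc(OCOC)c12 | intermediate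
8 | lithium enolate of 7 | CC(C)C[C@H]1C(C)=C(O[Li])Oc2cc(OCOC)cc(OCOC)c12 | intermediate (not isolated)
9 | (3R,4R)-3-(hydroxymethyl)-5,7-bis(methoxymethoxy)-3-methyl-4-(2-methylpropyl)-3,4-dihydro-2H-chromen-2-one | CC(C)C[C@H]1[C@](C)(CO)C(=O)Oc2cc(OCOC)cc(OCOC)c12 | intermediate
10 | (3R,4R)-3-{[tert-butyl(dimethyl)silyl]oxymethyl}-5,7-bis(methoxymethoxy)-3-methyl-4-(2-methylpropyl)-3,4-dihydro-2H-chromen-2-one | CC(C)C[C@H]1[C@](C)(CO[Si](C)(C)C(C)(C)C)C(=O)Oc2cc(OCOC)cc(OCOC)c12 | intermediate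
11 | (3R,4R)-3-{[tert-butyl(dimethyl)silyl]oxymethyl}-5,7-bis(methoxymethoxy)-3-methyl-4-(2-methylpropyl)-3,4-dihydro-2H-chromen-2-ol, both C2 epimers | CC(C)C[C@H]1[C@](C)(CO[Si](C)(C)C(C)(C)C)C(O)Oc2cc(OCOC)cc(OCOC)c12 | intermediate
12 | 2-[(3R,4S)-3-{[tert-butyl(dimethyl)silyl]oxymethyl}-3,6-dimethylhept-1-en-4-yl]-3,5-bis(methoxymethoxy)phenol | CC(C)C[C@H](c1c(O)cc(OCOC)cc1OCOC)[C@](C)(CO[Si](C)(C)C(C)(C)C)C=C | intermediate
13 | tert-butyl{[(2R,3S)-2-ethenyl-2,5-dimethyl-3-[2,4,6-tris(methoxymethoxy)phenyl]hexyl]oxy}dimethylsilane | CC(C)C[C@H](c1c(OCOC)cc(OCOC)cc1OCOC)[C@](C)(CO[Si](C)(C)C(C)(C)C)C=C | intermediate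
14 | prop-2-yn-1-ol | C#CCO | starting material
15 | 4-methyl-2,5-dihydro-1,2-oxamagnesole (cyclic vinylmagnesium alkoxide) | CC1=C[Mg]OC1 | intermediate (not isolated)
16 | (2Z)-3-iodo-2-methylprop-2-en-1-ol | OC/C(C)=C\I | intermediate
17 | (2Z)-3-iodo-2-methylprop-2-enal | O=C/C(C)=C\I | intermediate (not isolated)
18 | methyl (2E,4Z)-5-iodo-4-methylpenta-2,4-dienoate | COC(=O)/C=C/C(C)=C\I | intermediate
19 | (2E,4Z)-5-iodo-4-methylpenta-2,4-dien-1-ol | OC/C=C/C(C)=C\I | intermediate
20 | [(1R,2R)-2-[(1Z)-1-iodoprop-1-en-2-yl]cyclopropyl]methanol | I/C=C(/C)[C@@H]1C[C@H]1CO | intermediate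
21 | (1R,2R)-2-[(1Z)-1-iodoprop-1-en-2-yl]cyclopropane-1-carboxylic acid | I/C=C(/C)[C@@H]1C[C@H]1C(=O)O | intermediate
22 | methyl (1R,2R)-2-[(1Z)-1-iodoprop-1-en-2-yl]cyclopropane-1-carboxylate | I/C=C(/C)[C@@H]1C[C@H]1C(=O)OC | intermediate
23 | B-alkyl-9-borabicyclo[3.3.1]nonane formed from 13 (boron on the former terminal vinyl carbon) | CC(C)C[C@H](c1c(OCOC)cc(OCOC)cc1OCOC)[C@](C)(CO[Si](C)(C)C(C)(C)C)CCB1C2CCCC1CCC2 | intermediate (not isolated)
24 | methyl (1R,2R)-2-[(2Z,6R,7S)-6-{[tert-butyl(dimethyl)silyl]oxymethyl}-6,9-dimethyl-7-[2,4,6-tris(methoxymethoxy)phenyl]dec-2-en-2-yl]cyclopropane-1-carboxylate | CC(C)C[C@H](c1c(OCOC)cc(OCOC)cc1OCOC)[C@](C)(CO[Si](C)(C)C(C)(C)C)CC/C=C(/C)[C@@H]1C[C@H]1C(=O)OC | intermediate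
25 | methyl (1R,2R)-2-[(2Z,6R,7S)-6-(hydroxymethyl)-6,9-dimethyl-7-[2,4,6-tris(methoxymethoxy)phenyl]dec-2-en-2-yl]cyclopropane-1-carboxylate | CC(C)C[C@H](c1c(OCOC)cc(OCOC)cc1OCOC)[C@](C)(CO)CC/C=C(/C)[C@@H]1C[C@H]1C(=O)OC | intermediate
26 | methyl (1R,2R)-2-[(2Z,6R,7R)-6-formyl-6,9-dimethyl-7-[2,4,6-tris(methoxymethoxy)phenyl]dec-2-en-2-yl]cyclopropane-1-carboxylate | CC(C)C[C@H](c1c(OCOC)cc(OCOC)cc1OCOC)[C@](C)(C=O)CC/C=C(/C)[C@@H]1C[C@H]1C(=O)OC | intermediate
27 | methyl (1R,2R)-2-[(2Z,6R,7S)-6-ethynyl-6,9-dimethyl-7-[2,4,6-tris(methoxymethoxy)phenyl]dec-2-en-2-yl]cyclopropane-1-carboxylate | CC(C)C[C@H](c1c(OCOC)cc(OCOC)cc1OCOC)[C@](C)(C#C)CC/C=C(/C)[C@@H]1C[C@H]1C(=O)OC | intermediate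
28 | methyl (1R,3aR,7R)-1,4-dimethyl-1-{(1S)-3-methyl-1-[2,4,6-tris(methoxymethoxy)phenyl]butyl}-1,2,3,3a,6,7-hexahydroazulene-7-carboxylate | CC(C)C[C@H](c1c(OCOC)cc(OCOC)cc1OCOC)[C@@]1(C)CC[C@H]2C1=C[C@H](C(=O)OC)CC=C2C | intermediate
29 | methyl (1R,3aR,4R,7R)-1,4-dimethyl-1-{(1S)-3-methyl-1-[2,4,6-tris(methoxymethoxy)phenyl]butyl}-1,2,3,3a,4,5,6,7-octahydroazulene-7-carboxylate | CC(C)C[C@H](c1c(OCOC)cc(OCOC)cc1OCOC)[C@@]1(C)CC[C@H]2C1=C[C@H](C(=O)OC)CC[C@H]2C | intermediate
30 | 2-[(1R,3aR,4R,7R)-1,4-dimethyl-1-{(1S)-3-methyl-1-[2,4,6-tris(methoxymethoxy)phenyl]butyl}-1,2,3,3a,4,5,6,7-octahydroazulen-7-yl]propan-2-ol | CC(C)C[C@H](c1c(OCOC)cc(OCOC)cc1OCOC)[C@@]1(C)CC[C@H]2C1=C[C@H](C(C)(C)O)CC[C@H]2C | intermediate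
31 | lithium alkoxide of 30 lithiated at one free ring position | CC(C)C[C@H](c1c(OCOC)c([Li])c(OCOC)cc1OCOC)[C@@]1(C)CC[C@H]2C1=C[C@H](C(C)(C)O[Li])CC[C@H]2C | intermediate (not isolated)
32 | lithium α-(dimethylamino)alkoxide formed from 31 and DMF | CC(C)C[C@H](c1c(OCOC)c(C(O[Li])N(C)C)c(OCOC)cc1OCOC)[C@@]1(C)CC[C@H]2C1=C[C@H](C(C)(C)O[Li])CC[C@H]2C | intermediate (not isolated)
33 | 32 lithiated at the second free ring position | CC(C)C[C@H](c1c(OCOC)c(C(O[Li])N(C)C)c(OCOC)c([Li])c1OCOC)[C@@]1(C)CC[C@H]2C1=C[C@H](C(C)(C)O[Li])CC[C@H]2C | intermediate (not isolated)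
34 | 5-[(1S)-1-[(1R,3aR,4R,7R)-7-(2-hydroxypropan-2-yl)-1,4-dimethyl-1,2,3,3a,4,5,6,7-octahydroazulen-1-yl]-3-methylbutyl]-2,4,6-tris(methoxymethoxy)benzene-1,3-dicarbaldehyde | CC(C)C[C@H](c1c(OCOC)c(C=O)c(OCOC)c(C=O)c1OCOC)[C@@]1(C)CC[C@H]2C1=C[C@H](C(C)(C)O)CC[C@H]2C | intermediate
35 | 5-[(1S)-1-[(1R,3aR,4R,7R)-7-(2-hydroxypropan-2-yl)-1,4-dimethyl-1,2,3,3a,4,5,6,7-octahydroazulen-1-yl]-3-methylbutyl]-2,4,6-trihydroxybenzene-1,3-dicarbaldehyde | CC(C)C[C@H](c1c(O)c(C=O)c(O)c(C=O)c1O)[C@@]1(C)CC[C@H]2C1=C[C@H](C(C)(C)O)CC[C@H]2C | target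

**Totals**

Total step count: 24. Longest linear sequence: 18 (steps 1–9 and 16–24); steps 10–15 make the cyclopropyl vinyl iodide.

**Steps most likely to fail**

Step 20. The tether sits cis to the ring on the alkene, which strains the rotamer needed for ring opening; the cyclopropane may therefore open slowly or at its unsubstituted bond, and the alkene may isomerise before the alkyne inserts. The fallback sets out from 27 and returns at 28. Reduction of the ester with i-Bu2AlH should give the cyclopropylmethanol F1, and Dess–Martin oxidation the cyclopropanecarbaldehyde F2. The formyl group is smaller and a stronger acceptor than the ester, so it weakens the adjacent ring bond further. Cycloaddition of F2 with [Rh(CO)2Cl]2 should give the bicyclic aldehyde F3, which is oxidised at once (NaClO2, NaH2PO4, 2-methylbut-2-ene) to the bicyclic acid F4 and methylated with TMSCHN2 to 28.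

Step 21. The ester may bind the metal too weakly, so that hydrogen adds to the wrong face of C4=C5 or also to C8=C8a. The fallback sets out from 28 and returns at 30, with the order of the two steps reversed. MeLi/CeCl3 at −78 °C should give the diene carbinol F5. Its tertiary hydroxyl lies on the same face as the ester did and is a stronger donor, and it then directs hydrogenation of C4=C5 with [Rh(nbd)(dppb)]BF4 under H2 in CH2Cl2. The C8=C8a alkene stays screened on that face by the benzylic substituent.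

Step 3. The conjugate reduction may give low enantioselectivity next to the peri OMOM group, or reduce the lactone further to the lactol. The fallback sets out from 1 and returns at 5, setting the benzylic centre with an oxazolidinone auxiliary. Phloroglucinol 1 is converted with NaH and MOMCl into 1,3,5-tris(methoxymethoxy)benzene F6. (2E)-5-Methylhex-2-enoic acid is joined to (4R)-4-phenyl-1,3-oxazolidin-2-one (pivaloyl chloride, Et3N, then the lithiated auxiliary) to give the enoyl imide F7. F6 is lithiated with n-BuLi, transmetalated with MgBr2·OEt2 and CuBr·SMe2, and added to F7 anti to the phenyl group of the chelated imide, giving the adduct F8 with the (3S) benzylic centre. Aqueous HCl in THF, then TsOH in toluene at 80 °C, removes the MOM groups and closes the lactone with release of the auxiliary, giving the dihydroxy lactone F9. MOMCl and i-Pr2NEt return to 5.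

**Further compounds**

F1 | step 20 | [(1R,2R)-2-[(2Z,6R,7S)-6-ethynyl-6,9-dimethyl-7-[2,4,6-tris(methoxymethoxy)phenyl]dec-2-en-2-yl]cyclopropyl]methanol | CC(C)C[C@H](c1c(OCOC)cc(OCOC)cc1OCOC)[C@](C)(C#C)CC/C=C(/C)[C@@H]1C[C@H]1CO
F2 | step 20 | (1R,2R)-2-[(2Z,6R,7S)-6-ethynyl-6,9-dimethyl-7-[2,4,6-tris(methoxymethoxy)phenyl]dec-2-en-2-yl]cyclopropane-1-carbaldehyde | CC(C)C[C@H](c1c(OCOC)cc(OCOC)cc1OCOC)[C@](C)(C#C)CC/C=C(/C)[C@@H]1C[C@H]1C=O
F3 | step 20 | (1R,3aR,7R)-1,4-dimethyl-1-{(1S)-3-methyl-1-[2,4,6-tris(methoxymethoxy)phenyl]butyl}-1,2,3,3a,6,7-hexahydroazulene-7-carbaldehyde | CC(C)C[C@H](c1c(OCOC)cc(OCOC)cc1OCOC)[C@@]1(C)CC[C@H]2C1=C[C@H](C=O)CC=C2C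
F4 | step 20 | (1R,3aR,7R)-1,4-dimethyl-1-{(1S)-3-methyl-1-[2,4,6-tris(methoxymethoxy)phenyl]butyl}-1,2,3,3a,6,7-hexahydroazulene-7-carboxylic acid | CC(C)C[C@H](c1c(OCOC)cc(OCOC)cc1OCOC)[C@@]1(C)CC[C@H]2C1=C[C@H](C(=O)O)CC=C2C
F5 | step 21 | 2-[(1R,3aR,7R)-1,4-dimethyl-1-{(1S)-3-methyl-1-[2,4,6-tris(methoxymethoxy)phenyl]butyl}-1,2,3,3a,6,7-hexahydroazulen-7-yl]propan-2-ol | CC(C)C[C@H](c1c(OCOC)cc(OCOC)cc1OCOC)[C@@]1(C)CC[C@H]2C1=C[C@H](C(C)(C)O)CC=C2C
F6 | step 3 | 1,3,5-tris(methoxymethoxy)benzene | COCOc1cc(OCOC)cc(OCOC)c1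
F7 | step 3 | (4R)-3-[(2E)-5-methylhex-2-enoyl]-4-phenyl-1,3-oxazolidin-2-one | CC(C)C/C=C/C(=O)N1[C@H](c2ccccc2)COC1=O
F8 | step 3 | (4R)-3-[(3S)-5-methyl-3-[2,4,6-tris(methoxymethoxy)phenyl]hexanoyl]-4-phenyl-1,3-oxazolidin-2-one | CC(C)C[C@H](c1c(OCOC)cc(OCOC)cc1OCOC)CC(=O)N1[C@H](c2ccccc2)COC1=O
F9 | step 3 | (4S)-5,7-dihydroxy-4-(2-methylpropyl)-3,4-dihydro-2H-chromen-2-one | CC(C)C[C@H]1CC(=O)Oc2cc(O)cc(O)c12
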